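The route rests on disconnecting C11–C12. C12, the lone stereocentre, is a carbinol carbon flanked by two near-identical CH2 arms (C11 and C13), so it is treated as a secondary boronate: a racemic C12 α-chloroboronate carrying the C13–C17 (Z)-alkenyl arm is joined to a C1–C11 homoallylic alkylzinc bromide that bears the silyl-protected resorcinol ring (ring A, a spectator; no ring is closed). One enantioconvergent nickel-catalysed coupling forms C11–C12 and sets C12 under ligand control, with both Z alkenes (C8=C9, C14=C15) already in place. Stereoretentive C–B oxidation and desilylation finish the synthesis.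

Key step: step 10

Assumptions (remarks on the chemistry):
- Chain atoms carry the target numbering: C1 is bonded to ring A and C17 is the methyl end.
- 2-(But-3-yn-1-yloxy)oxane is taken as the commercial racemic THP ether; its acetal stereocentre is removed later and is of no consequence.
- The enantiomer of the chiral diamine that delivers the 12S boronate is to be fixed in a small trial run (oxidation, then MTPA ester analysis); both enantiomers of the ligand are commercial.

Step 1
Reactants: 1 (E)-penta-1,3-diene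
Product: 2 4,4,5,5-tetramethyl-2-[(2Z)-pent-2-en-1-yl]-1,3,2-dioxaborolane
Conditions: HBpin (1.0 equiv), 1 (1.2 equiv), Ni(cod)2 (2.5 mol%), PCy3 (2.5 mol%), toluene, 0 °C → rt
Reagents that add atoms: pinacolborane, [H]B1OC(C)(C)C(C)(C)O1
Why: Nickel-catalysed 1,4-hydroboration of a 1,3-diene, in which zerovalent nickel binds the s-cis diene and delivers boron to the unsubstituted terminus and hydrogen to the methyl-bearing terminus through an anti π-allylnickel species, so that the new internal alkene (the future C14=C15) should be Z.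

Step 2
Reactants: 2 4,4,5,5-tetramethyl-2-[(2Z)-pent-2-en-1-yl]-1,3,2-dioxaborolane
Product: 4 rac-2-[(3Z)-1-chlorohex-3-en-1-yl]-4,4,5,5-tetramethyl-1,3,2-dioxaborolane, via lithium dichloromethyl borate complex 3 (not isolated)
Conditions: CH2Cl2 (1.4 equiv), n-BuLi (1.1 equiv), THF, −100 °C; then 2; ZnCl2 (0.7 equiv), −100 °C → rt; bulb-to-bulb distillation
Reagents that add atoms: dichloromethane (as LiCHCl2), ClCCl
Why: Matteson homologation, in which LiCHCl2 adds to boron and the allylic CH2 migrates 1,2 with loss of chloride, inserting a CHCl unit (the future C12) between boron and the pentenyl group without allylic transposition or change of the Z alkene; C12 is deliberately formed racemic.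

Step 3
Reactants: 5 5-bromobenzene-1,3-diol
Product: 6 1-bromo-3,5-bis[(tert-butyldimethylsilyl)oxy]benzene
Conditions: TBSCl (2.4 equiv), imidazole (5 equiv), DMF, rt
Reagents that add atoms: tert-butyl(chloro)dimethylsilane, CC(C)(C)[Si](C)(C)Cl
Why: Standard imidazole-promoted O-silylation of both phenols, giving ethers that should withstand the Grignard, zinc and nickel steps and fall to fluoride at the end.

Step 4
Reactants: 7 2-(but-3-yn-1-yloxy)oxane; 8 1,7-dibromoheptane
Product: 10 2-[(11-bromoundec-3-yn-1-yl)oxy]oxane, via lithium acetylide 9 (not isolated)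
Conditions: n-BuLi (1.0 equiv), THF, −78 → 0 °C; then 8 (3 equiv), DMPU, 0 °C → rt
Reagents that add atoms: none
Why: SN2 alkylation of a lithium acetylide by a primary bromide, with a threefold excess of the symmetrical dibromide (recovered by distillation) to suppress double alkylation; doing this before the arene is attached keeps the aryl silyl ethers away from the basic acetylide medium.

Step 5
Reactants: 6 1-bromo-3,5-bis[(tert-butyldimethylsilyl)oxy]benzene; 10 2-[(11-bromoundec-3-yn-1-yl)oxy]oxane
Product: 12 2-[(11-{3,5-bis[(tert-butyldimethylsilyl)oxy]phenyl}undec-3-yn-1-yl)oxy]oxane, via arylmagnesium bromide 11 (not isolated)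
Conditions: 6 (1.3 equiv), Mg turnings (I2-activated), THF, 50 °C; then 10 (1.0 equiv), Li2CuCl4 (3 mol%), THF/NMP, 0 °C → rt
Reagents that add atoms: none
Why: Copper-catalysed Kumada-type coupling of an aryl Grignard reagent with a primary alkyl bromide via an arylcuprate, to which the internal alkyne, the THP acetal and the aryl silyl ethers are inert at or below rt; magnesium sits meta to both silyloxy groups, so no silyl shift to carbon can occur.

Step 6
Reactants: 12 2-[(11-{3,5-bis[(tert-butyldimethylsilyl)oxy]phenyl}undec-3-yn-1-yl)oxy]oxane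
Product: 13 11-{3,5-bis[(tert-butyldimethylsilyl)oxy]phenyl}undec-3-yn-1-ol
Conditions: PPTS (0.1 equiv), MeOH, 45 °C
Reagents that add atoms: none
Why: Acid-catalysed transacetalisation with methanol removes the THP group under mild conditions that aryl TBS ethers tolerate.

Step 7
Reactants: 13 11-{3,5-bis[(tert-butyldimethylsilyl)oxy]phenyl}undec-3-yn-1-ol
Product: 14 (3Z)-11-{3,5-bis[(tert-butyldimethylsilyl)oxy]phenyl}undec-3-en-1-ol
Conditions: H2 (1 atm), Pd/CaCO3 poisoned with Pb(OAc)2, quinoline, EtOAc, rt, stopped after 1 equiv H2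
Reagents that add atoms: none
Why: Lindlar semihydrogenation, in which syn delivery of H2 on lead-poisoned palladium converts the C8≡C9 alkyne into the Z alkene without touching the silyl ethers or the alcohol.

Step 8
Reactants: 14 (3Z)-11-{3,5-bis[(tert-butyldimethylsilyl)oxy]phenyl}undec-3-en-1-ol
Product: 15 1-[(8Z)-11-bromoundec-8-en-1-yl]-3,5-bis[(tert-butyldimethylsilyl)oxy]benzene
Conditions: CBr4 (1.2 equiv), PPh3 (1.3 equiv), CH2Cl2, 0 °C
Reagents that add atoms: carbon tetrabromide, BrC(Br)(Br)Br
Why: Appel reaction, in which the primary alcohol is activated as an alkoxyphosphonium ion and displaced by bromide (SN2) under neutral conditions that leave the Z alkene and the silyl ethers intact.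

Step 9
Reactants: 15 1-[(8Z)-11-bromoundec-8-en-1-yl]-3,5-bis[(tert-butyldimethylsilyl)oxy]benzene
Product: 16 [(3Z)-11-{3,5-bis[(tert-butyldimethylsilyl)oxy]phenyl}undec-3-en-1-yl]zinc bromide
Conditions: Zn dust (1.5 equiv), I2 (5 mol%), DMA, 70 °C; used as a titrated DMA solution
Reagents that add atoms: zinc, [Zn]
Why: Direct oxidative insertion of iodine-activated zinc into a primary alkyl bromide in an amide solvent, a neutral organozinc formation that Z-homoallylic halides and silyl ethers normally survive unchanged.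

Step 10
Reactants: 4 rac-2-[(3Z)-1-chlorohex-3-en-1-yl]-4,4,5,5-tetramethyl-1,3,2-dioxaborolane; 16 [(3Z)-11-{3,5-bis[(tert-butyldimethylsilyl)oxy]phenyl}undec-3-en-1-yl]zinc bromide
Product: 17 (8Z,12S,14Z)-1-{3,5-bis[(tert-butyldimethylsilyl)oxy]phenyl}-12-(4,4,5,5-tetramethyl-1,3,2-dioxaborolan-2-yl)heptadeca-8,14-diene
Conditions: NiBr2·diglyme (10 mol%), (1R,2R)- or (1S,2S)-N,N′-dimethyl-1,2-diphenylethane-1,2-diamine (13 mol%, enantiomer per the assumption above), 4 (1.0 equiv), 16 (1.5 equiv), THF/DMA, 0 °C
Reagents that add atoms: none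
Why: Monovalent nickel, generated from the divalent precatalyst by the zinc reagent, abstracts chlorine from either enantiomer of 4 to give one planar α-boryl radical at C12, which is captured by the diamine-bound alkylnickel species formed by transmetallation from 16; reductive elimination from trivalent nickel then forms C11–C12. The closest known reaction type is the enantioconvergent nickel/chiral-diamine Negishi coupling of racemic α-haloboronates with primary alkylzinc halides, which tolerates silyl ethers and alkenes. No ring is closed. The C12 stereocentre is set by the chiral ligand alone, because the configuration of 4 is erased at the radical stage. The step needs face selectivity in the radical capture (supplied by the ligand) and must outrun reversible 3-exo closure of the C12 radical onto C14=C15, which would scramble that Z alkene; delocalisation of the radical into the empty boron orbital and fast capture by nickel at 0 °C should keep that closure uncompetitive. The homoallylic zinc reagent should transfer its alkyl group without touching C8=C9, and the bidentate diamine disfavours β-hydride elimination and chain walking.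

Step 11
Reactants: 17 (8Z,12S,14Z)-1-{3,5-bis[(tert-butyldimethylsilyl)oxy]phenyl}-12-(4,4,5,5-tetramethyl-1,3,2-dioxaborolan-2-yl)heptadeca-8,14-diene
Product: 18 (3Z,6S,9Z)-17-{3,5-bis[(tert-butyldimethylsilyl)oxy]phenyl}heptadeca-3,9-dien-6-ol
Conditions: NaBO3·4H2O (5 equiv), THF/H2O (1:1), rt
Reagents that add atoms: sodium perborate, [Na+].[O-]B1OO1
Why: Perborate oxidation of a secondary pinacol boronate, in which the peroxide adds to boron and C12 migrates to oxygen with retention, so the 12S configuration is carried into the carbinol; the Z alkenes are inert and any partial loss of an aryl silyl group in the mildly basic medium is harmless.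

Step 12
Reactants: 18 (3Z,6S,9Z)-17-{3,5-bis[(tert-butyldimethylsilyl)oxy]phenyl}heptadeca-3,9-dien-6-ol
Product: 19 5-[(8Z,12S,14Z)-12-hydroxyheptadeca-8,14-dien-1-yl]benzene-1,3-diol
Conditions: TBAF (2.4 equiv), AcOH (2.4 equiv), THF, 0 °C → rt, argon
Reagents that add atoms: none
Why: Fluoride-mediated cleavage of the two aryl silyl ethers, buffered with acetic acid so that the resorcinol is not exposed to air as its phenoxide; the secondary alcohol, the C12 stereocentre and both Z alkenes are unaffected.

Compound list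
1 | (E)-penta-1,3-diene | C/C=C/C=C | starting material
2 | 4,4,5,5-tetramethyl-2-[(2Z)-pent-2-en-1-yl]-1,3,2-dioxaborolane | CC/C=C\CB1OC(C)(C)C(C)(C)O1 | intermediate
3 | lithium (dichloromethyl)[(2Z)-pent-2-en-1-yl](pinacolato)borate | [Li+].CC/C=C\C[B-]1(C(Cl)Cl)OC(C)(C)C(C)(C)O1 | intermediate
4 | rac-2-[(3Z)-1-chlorohex-3-en-1-yl]-4,4,5,5-tetramethyl-1,3,2-dioxaborolane | CC/C=C\CC(Cl)B1OC(C)(C)C(C)(C)O1 | intermediate
5 | 5-bromobenzene-1,3-diol (5-bromoresorcinol) | Oc1cc(Br)cc(O)c1 | starting material
6 | 1-bromo-3,5-bis[(tert-butyldimethylsilyl)oxy]benzene | CC(C)(C)[Si](C)(C)Oc1cc(Br)cc(O[Si](C)(C)C(C)(C)C)c1 | intermediate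
7 | 2-(but-3-yn-1-yloxy)oxane (racemic THP ether of but-3-yn-1-ol) | C#CCCOC1CCCCO1 | starting material
8 | 1,7-dibromoheptane | BrCCCCCCCBr | starting material
9 | {4-[(oxan-2-yl)oxy]but-1-yn-1-yl}lithium | [Li]C#CCCOC1CCCCO1 | intermediate
10 | 2-[(11-bromoundec-3-yn-1-yl)oxy]oxane | BrCCCCCCCC#CCCOC1CCCCO1 | intermediate
11 | {3,5-bis[(tert-butyldimethylsilyl)oxy]phenyl}magnesium bromide | Br[Mg]c1cc(O[Si](C)(C)C(C)(C)C)cc(O[Si](C)(C)C(C)(C)C)c1 | intermediate
12 | 2-[(11-{3,5-bis[(tert-butyldimethylsilyl)oxy]phenyl}undec-3-yn-1-yl)oxy]oxane | CC(C)(C)[Si](C)(C)Oc1cc(CCCCCCCC#CCCOC2CCCCO2)cc(O[Si](C)(C)C(C)(C)C)c1 | intermediate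
13 | 11-{3,5-bis[(tert-butyldimethylsilyl)oxy]phenyl}undec-3-yn-1-ol | OCCC#CCCCCCCCc1cc(O[Si](C)(C)C(C)(C)C)cc(O[Si](C)(C)C(C)(C)C)c1 | intermediate
14 | (3Z)-11-{3,5-bis[(tert-butyldimethylsilyl)oxy]phenyl}undec-3-en-1-ol | OCC/C=C\CCCCCCCc1cc(O[Si](C)(C)C(C)(C)C)cc(O[Si](C)(C)C(C)(C)C)c1 | intermediate
15 | 1-[(8Z)-11-bromoundec-8-en-1-yl]-3,5-bis[(tert-butyldimethylsilyl)oxy]benzene | BrCC/C=C\CCCCCCCc1cc(O[Si](C)(C)C(C)(C)C)cc(O[Si](C)(C)C(C)(C)C)c1 | intermediate
16 | [(3Z)-11-{3,5-bis[(tert-butyldimethylsilyl)oxy]phenyl}undec-3-en-1-yl]zinc bromide | Br[Zn]CC/C=C\CCCCCCCc1cc(O[Si](C)(C)C(C)(C)C)cc(O[Si](C)(C)C(C)(C)C)c1 | intermediate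
17 | (8Z,12S,14Z)-1-{3,5-bis[(tert-butyldimethylsilyl)oxy]phenyl}-12-(4,4,5,5-tetramethyl-1,3,2-dioxaborolan-2-yl)heptadeca-8,14-diene | CC/C=C\C[C@@H](B1OC(C)(C)C(C)(C)O1)CC/C=C\CCCCCCCc1cc(O[Si](C)(C)C(C)(C)C)cc(O[Si](C)(C)C(C)(C)C)c1 | intermediate
18 | (3Z,6S,9Z)-17-{3,5-bis[(tert-butyldimethylsilyl)oxy]phenyl}heptadeca-3,9-dien-6-ol | CC/C=C\C[C@@H](O)CC/C=C\CCCCCCCc1cc(O[Si](C)(C)C(C)(C)C)cc(O[Si](C)(C)C(C)(C)C)c1 | intermediate
19 | 5-[(8Z,12S,14Z)-12-hydroxyheptadeca-8,14-dien-1-yl]benzene-1,3-diol | CC/C=C\C[C@@H](O)CC/C=C\CCCCCCCc1cc(O)cc(O)c1 | target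

Total step count: 12.
Longest linear sequence: 9 steps (steps 4–12 from 7 and 8; equally steps 3 and 5–12 from 5).

Steps most likely to fail

Step 10 carries the main risk. The capture of the C12 radical may be only partly face-selective, the radical may leak into reversible 3-exo closure onto C14=C15 and erode the Z geometry, or turnover with the functionalised zinc reagent may be slow. The fallback replaces catalyst control by auxiliary-controlled, stereospecific 1,2-migrations at boron. It sets out from 2 and 15 and comes back at 18.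
- Boronate 2 would be transesterified with (1S,2S,3R,5S)-pinanediol (Et2O, rt, pinacol washed out with water) to (1S,2S,3R,5S)-pinanediol [(2Z)-pent-2-en-1-yl]boronate F1.
- Matteson homologation of F1 (LiCHCl2, THF, −100 °C, then ZnCl2, → rt) should give, under control of the auxiliary, (1S,2S,3R,5S)-pinanediol [(1S,3Z)-1-chlorohex-3-en-1-yl]boronate F2.
- Bromide 15 would be converted with Mg in THF into [(3Z)-11-{3,5-bis[(tert-butyldimethylsilyl)oxy]phenyl}undec-3-en-1-yl]magnesium bromide F3.
- F3 would be added to F2 at −78 °C (ZnCl2, → rt), where 1,2-migration with inversion at C12 should give the (12S)-configured pinanediol boronate F4.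
- Oxidation of F4 as in step 11 (longer time, or NaOH/H2O2) releases pinanediol and returns the route at 18.

Step 5 is next. The copper-mediated bond formation between an sp2 and an sp3 carbon may be sluggish, letting Grignard homocoupling and elimination of the bromide compete, and magnesium insertion into the electron-rich aryl bromide may stall. The fallback reverses the polarity of the partners; it sets out from 10 and 6 and comes back at 12.
- Bromide 10 would be treated with zinc dust (I2 cat., DMA, 70 °C) to give {11-[(oxan-2-yl)oxy]undec-8-yn-1-yl}zinc bromide F5.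
- F5 would be joined to aryl bromide 6 in a palladium-catalysed Negishi coupling (Pd(OAc)2/SPhos, THF/DMA, rt), which avoids the aryl Grignard reagent altogether.

Step 9 is third. Incomplete insertion, Wurtz-type dimerisation or adventitious protonation would lower the titre, and radical character at C11 on the metal surface could erode the C8=C9 geometry. The fallback makes the same reagent by halogen–lithium exchange and transmetallation; it sets out from 14 and comes back at 16.
- Alcohol 14 would be converted (I2, PPh3, imidazole, CH2Cl2, 0 °C) into 1-[(8Z)-11-iodoundec-8-en-1-yl]-3,5-bis[(tert-butyldimethylsilyl)oxy]benzene F6.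
- Iodine–lithium exchange on F6 (t-BuLi, 2.1 equiv, Et2O/pentane, −78 °C) should give [(3Z)-11-{3,5-bis[(tert-butyldimethylsilyl)oxy]phenyl}undec-3-en-1-yl]lithium F7.
- Addition of ZnBr2 in THF (−78 → 0 °C) to F7 and dilution with DMA delivers 16 as a solution containing lithium halide.

Further compounds
F1 | step 10 | (1S,2S,3R,5S)-pinanediol [(2Z)-pent-2-en-1-yl]boronate | CC/C=C\CB1O[C@@H]2C[C@@H]3C[C@H]([C@@]2(O1)C)C3(C)C
F2 | step 10 | (1S,2S,3R,5S)-pinanediol [(1S,3Z)-1-chlorohex-3-en-1-yl]boronate | CC/C=C\C[C@@H](Cl)B1O[C@@H]2C[C@@H]3C[C@H]([C@@]2(O1)C)C3(C)C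
F3 | step 10 | [(3Z)-11-{3,5-bis[(tert-butyldimethylsilyl)oxy]phenyl}undec-3-en-1-yl]magnesium bromide | Br[Mg]CC/C=C\CCCCCCCc1cc(O[Si](C)(C)C(C)(C)C)cc(O[Si](C)(C)C(C)(C)C)c1
F4 | step 10 | (1S,2S,3R,5S)-pinanediol [(8Z,12S,14Z)-1-{3,5-bis[(tert-butyldimethylsilyl)oxy]phenyl}heptadeca-8,14-dien-12-yl]boronate | CC/C=C\C[C@@H](B1O[C@@H]2C[C@@H]3C[C@H]([C@@]2(O1)C)C3(C)C)CC/C=C\CCCCCCCc1cc(O[Si](C)(C)C(C)(C)C)cc(O[Si](C)(C)C(C)(C)C)c1
F5 | step 5 | {11-[(oxan-2-yl)oxy]undec-8-yn-1-yl}zinc bromide | Br[Zn]CCCCCCCC#CCCOC1CCCCO1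
F6 | step 9 | 1-[(8Z)-11-iodoundec-8-en-1-yl]-3,5-bis[(tert-butyldimethylsilyl)oxy]benzene | ICC/C=C\CCCCCCCc1cc(O[Si](C)(C)C(C)(C)C)cc(O[Si](C)(C)C(C)(C)C)c1
F7 | step 9 | [(3Z)-11-{3,5-bis[(tert-butyldimethylsilyl)oxy]phenyl}undec-3-en-1-yl]lithium | [Li]CC/C=C\CCCCCCCc1cc(O[Si](C)(C)C(C)(C)C)cc(O[Si](C)(C)C(C)(C)C)c1
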